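A point here is one percent of the starting complex charged, with a side product counting as two, and this flask is the autumn run carried on to 3.0 h.

- autumn: starting complex 0.10 M; incoming ligand 0.18 M; the very flask that is asked about, followed so far
- flask: starting complex 0.10 M; incoming ligand 0.180 M; time 3.0 h

autumn run (percent of the starting complex charged)

| time / min | starting complex / % | complex with two exchanged / % | side product / % |
|---|---|---|---|
| 8.00 | 25.9 | 20.5 | 5.2 |
| 25.0 | 16.0 | 18.3 | 12.8 |
| 40.0 | 14.0 | 15.6 | 16.5 |
| 60.0 | 12.3 | 13.0 | 20.7 |
| 90.0 | 9.1 | 11.3 | 25.5 |

(scatter of a reading: 0.3 percentage points)

* the state of affairs at 3.0 h: stopped, and by what, or still going (it is still moving / all of the starting complex has reacted)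
* share of the starting complex used up at 3.0 h
* complex with two exchanged at 3.0 h, in percent of the starting complex charged
* side product at 3.0 h, in percent of the starting complex charged

- percentages count the starting complex that a species holds: one side product counts as two
- the reaction counts as stopped when no species that holds the starting complex changes by six tenths of a point or more over the second half of the time

Between 40.0 min and 90.0 min the autumn flask's starting complex falls 4.9 percentage points and its complex with two exchanged 4.3 points, while the side product gains 9 points. So I read the two as partners consuming each other, one for one. Their mean share goes from 14.8% to 10.2%. The climb per minute of its reciprocal, taken as a fraction of the charge, reads as the pair constant 0.0609 min⁻¹, a second-order rate constant. The gap between the partners reads 1.5 points.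

Which input must you trust? A gap off by one reading's scatter shifts each partner 0.15 points and leaves the mean untouched. The same slip in the mean at 90.0 min arrives at 3.0 h as 0.12 points. The constant off by 10% moves the mean 0.23 points, so the constant needs the most care.

The pace at 90.0 min, held over the remaining time, gives a fall of 5.7 points. But pace goes with the square of the mean, so I add to the reciprocal instead and get a mean of 6.54%. For this flask my reckoning is then a conversion of 94.2%, 7.29% complex with two exchanged and 32.8% side product. The mean falls 3.7 points against the margin of 0.6 points, so the flask is still moving.

The forecast says it is still moving, with conversion 94.1%, complex with two exchanged 7.6% and side product 32.5%; it too pairs starting complex with complex with two exchanged to make the side product, and puts the rest of the charge in “an unlisted pool that stops changing after the fast early phase”. Its complex figure stands above mine.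

The flask gives: it is still moving, conversion 93.9%, complex with two exchanged 7.73%, side product 32.5%. The incoming ligand, the limiting reagent, stands at 0%. From the pair's mean of 6.90% in this flask, the constant gives 3.97 h more to halve it.

    complex with one exchanged + incoming ligand → leaving ligand + complex with two exchanged (k = 3.10 M⁻¹ min⁻¹)
    complex with three exchanged + incoming ligand → leaving ligand + complex with four exchanged (k = 1.40 M⁻¹ min⁻¹)
    complex with two exchanged + incoming ligand → leaving ligand + complex with three exchanged (k = 3.10 M⁻¹ min⁻¹)
    2 starting complex → homo dimer (k = 9.20 × 10⁻⁴ M⁻¹ min⁻¹)
    starting complex + incoming ligand → leaving ligand + complex with one exchanged (k = 1.90 M⁻¹ min⁻¹)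
    starting complex + complex with two exchanged → side product (k = 0.560 M⁻¹ min⁻¹)

Read at 5.0 h, the same flask should by the constant hold a mean of 4.58%, so complex with two exchanged 5.33% and side product 37.1%. The computed flask gives 5.58% and 36.8%.

(Readings and results are calculated from invented constants, and the scatter is random.)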